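**Retrosynthetic overview**

1. Quinone ring, made last: thermal ring expansion of a macrocyclic 4-ethynyl-4-hydroxycyclobut-2-enone (four squarate carbons plus two acetylene carbons give the six-membered quinone); it is an isomerisation and delivers the unprotected target.
2. 18-Membered ring: closed before that at the squarate C–OAr bond, by high-dilution addition–elimination of the ring-C phenol on a chlorocyclobutenedione (an ester-type bond formation).
3. Squarate–CH2 bond from an arylethyl Grignard reagent and diisopropyl squarate; ring A–O–ring B by Ullmann coupling; ring B–CH2CH2–ring C by Wittig reaction and hydrogenation.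
4. Order of ring formation: the three arenes and the four-membered ring are purchased, then the macrocycle (step 10), then the quinone ring (step 12).
5. Enabling feature: in the quinone ring, C1(=O) and C4(=O) flank C2(OAr)=C3(CH2), which is the atom pattern of a 3-aryloxy-4-alkylcyclobut-3-ene-1,2-dione, and C5 and C6 are both CH (acetylene). Because both are CH, either squarate carbonyl may take the acetylide, and the macrocycle spans only C2/C3, which stay syn throughout.

Key step: step 12

Assumption: the target SMILES contains no stereocentre and the macrocycle is taken as conformationally mobile (achiral), so no enantiocontrol is needed; the carbinol centre of compound 20 is racemic and is destroyed in step 12.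

**Route**

Step 1
Reactants: 1 3,4-dihydroxybenzaldehyde
Product: 2 3-hydroxy-4-(methoxymethoxy)benzaldehyde
Conditions: MOMCl (1.05 equiv), K2CO3 (1.1 equiv), acetone, 0 °C → rt
Reagents that add atoms: chloromethyl methyl ether, COCCl
Why: Williamson-type O-alkylation; the 4-OH, para to the formyl group, is the more acidic phenol and should be alkylated selectively with one equivalent of weak base.

Step 2
Reactants: 2 3-hydroxy-4-(methoxymethoxy)benzaldehyde; 3 2-(4-bromophenyl)ethanol
Product: 4 3-[4-(2-hydroxyethyl)phenoxy]-4-(methoxymethoxy)benzaldehyde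
Conditions: CuI (10 mol %), picolinic acid (20 mol %), K3PO4 (2 equiv), DMSO, 90 °C
Reagents that add atoms: none
Why: Ligand-accelerated Ullmann diaryl ether synthesis; the copper/picolinate system arylates phenols in preference to aliphatic alcohols and tolerates ortho-alkoxy phenols and aldehydes.

Step 3
Reactants: 5 3-hydroxybenzyl alcohol
Product: 6 (3-hydroxybenzyl)triphenylphosphonium bromide
Conditions: PPh3·HBr, MeCN, reflux
Reagents that add atoms: triphenylphosphine hydrobromide, [Br-].c1ccc(cc1)[PH+](c1ccccc1)c1ccccc1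
Why: Triphenylphosphine hydrobromide converts benzylic alcohols directly into benzylphosphonium salts (acid-promoted nucleophilic substitution at the benzylic carbon), and the phenol does not interfere.

Step 4
Reactants: 4 3-[4-(2-hydroxyethyl)phenoxy]-4-(methoxymethoxy)benzaldehyde; 6 (3-hydroxybenzyl)triphenylphosphonium bromide
Product: 8 3-{2-[3-[4-(2-hydroxyethyl)phenoxy]-4-(methoxymethoxy)phenyl]ethenyl}phenol (E/Z mixture), via potassium 3-[(triphenylphosphoranylidene)methyl]phenolate 7 (not isolated)
Conditions: 6 (1.2 equiv), KOtBu (2.5 equiv), THF, 0 °C; then 4, 0 °C → rt; aq NH4Cl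
Reagents that add atoms: none
Why: Wittig olefination with a semi-stabilised benzylic ylide generated as its phenolate with two equivalents of base; the E/Z ratio is of no consequence because the alkene is saturated in step 5.

Step 5
Reactants: 8 3-{2-[3-[4-(2-hydroxyethyl)phenoxy]-4-(methoxymethoxy)phenyl]ethenyl}phenol
Product: 9 3-{2-[3-[4-(2-hydroxyethyl)phenoxy]-4-(methoxymethoxy)phenyl]ethyl}phenol
Conditions: H2 (1 atm), 10% Pd/C, EtOAc, rt
Reagents that add atoms: none
Why: Heterogeneous catalytic hydrogenation should saturate both stilbene isomers to the bibenzyl, while the MOM ether, the diaryl ether and the alcohol are inert.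

Step 6
Reactants: 9 3-{2-[3-[4-(2-hydroxyethyl)phenoxy]-4-(methoxymethoxy)phenyl]ethyl}phenol
Product: 10 3-{2-[3-[4-(2-bromoethyl)phenoxy]-4-(methoxymethoxy)phenyl]ethyl}phenol
Conditions: CBr4, PPh3, CH2Cl2, 0 °C
Reagents that add atoms: carbon tetrabromide, BrC(Br)(Br)Br
Why: Appel reaction converts the primary alcohol into the bromide under neutral conditions; the phenol is not a substrate and the MOM acetal should survive.

Step 7
Reactants: 10 3-{2-[3-[4-(2-bromoethyl)phenoxy]-4-(methoxymethoxy)phenyl]ethyl}phenol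
Product: 11 2-[4-(2-bromoethyl)phenoxy]-1-(methoxymethoxy)-4-{2-[3-(methoxymethoxy)phenyl]ethyl}benzene
Conditions: MOMCl, iPr2NEt, CH2Cl2, 0 °C → rt
Reagents that add atoms: chloromethyl methyl ether, COCCl
Why: O-Alkylation of the phenol with MOMCl under Hünig's base (acetal protection) removes the only acidic proton before Grignard formation, and the primary bromide is inert to the hindered amine.

Step 8
Reactants: 11 2-[4-(2-bromoethyl)phenoxy]-1-(methoxymethoxy)-4-{2-[3-(methoxymethoxy)phenyl]ethyl}benzene; 12 3,4-diisopropoxycyclobut-3-ene-1,2-dione (diisopropyl squarate)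
Product: 16 3-isopropoxy-4-[2-(4-{2-(methoxymethoxy)-5-[2-(3-(methoxymethoxy)phenyl)ethyl]phenoxy}phenyl)ethyl]cyclobut-3-ene-1,2-dione, via the arylethylmagnesium bromide 13 (not isolated), via the bromomagnesium alkoxide of the squarate 1,2-adduct 14 (not isolated), via the O-trifluoroacetate of the 1,2-adduct 15 (not isolated)
Conditions: Mg, THF, rt → 40 °C; cannulated into 12 (1.3 equiv), THF, −78 °C; TFAA (1.5 equiv), −78 °C; aq NH4Cl, → rt
Reagents that add atoms: none
Why: Grignard 1,2-addition to one carbonyl of the dialkyl squarate followed by trifluoroacetylation of the alkoxide, ionisation, capture of the isopropoxy-stabilised cation by water and loss of isopropanol (squarate addition/carbonyl transposition) should give the 3-alkoxy-4-alkylcyclobutenedione with both MOM ethers intact.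

Step 9
Reactants: 16 3-isopropoxy-4-[2-(4-{2-(methoxymethoxy)-5-[2-(3-(methoxymethoxy)phenyl)ethyl]phenoxy}phenyl)ethyl]cyclobut-3-ene-1,2-dione
Product: 17 3-hydroxy-4-[2-(4-{2-hydroxy-5-[2-(3-hydroxyphenyl)ethyl]phenoxy}phenyl)ethyl]cyclobut-3-ene-1,2-dione
Conditions: 6 M aq HCl, THF, 45 °C
Reagents that add atoms: water, O
Why: Acid-catalysed hydrolysis cleaves the vinylogous isopropyl ester by addition–elimination of water to the strongly acidic semisquaric acid and removes both MOM acetals in the same operation, while diaryl ether and bibenzyl units are inert.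

Step 10
Reactants: 17 3-hydroxy-4-[2-(4-{2-hydroxy-5-[2-(3-hydroxyphenyl)ethyl]phenoxy}phenyl)ethyl]cyclobut-3-ene-1,2-dione
Product: 19 macrocyclic cyclobutenedione (18-membered ring; C3 of the cyclobut-3-ene-1,2-dione bonded to the ring-C oxygen, C4 to the CH2CH2 chain; ring-B phenol free), via 3-chloro-4-[2-(4-{2-hydroxy-5-[2-(3-hydroxyphenyl)ethyl]phenoxy}phenyl)ethyl]cyclobut-3-ene-1,2-dione 18 (not isolated)
Conditions: (COCl)2 (1.05 equiv), DMF (cat.), CH2Cl2, 0 °C, then evaporation; syringe-pump addition (12 h) to iPr2NEt (3 equiv), CH2Cl2, rt (final 1 mM)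
Reagents that add atoms: none
Why: Oxalyl chloride/DMF converts the vinylogous carboxylic acid into the vinylogous acid chloride (phenols are not acylated without base), and under pseudo-high dilution the ring-C phenol should displace chloride by addition–elimination (acylation-type macrocyclisation), while the hindered, hydrogen-bonded ring-B phenol could only close a strained 12-membered [8]paracyclophane ring and stays free.

Step 11
Reactants: 19 macrocyclic cyclobutenedione
Product: 20 macrocyclic 4-ethynyl-4-hydroxycyclobut-2-en-1-one (racemic; the carbinol carbon lies next to the aryloxy-bearing alkene carbon)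
Conditions: HC≡CMgBr (3 equiv), THF, −78 → −20 °C; aq NH4Cl
Reagents that add atoms: ethynylmagnesium bromide, C#C[Mg]Br
Why: The first equivalent deprotonates the phenol and the acetylide then adds 1,2 (acetylide carbonyl addition) to the ketone-like carbonyl next to the aryloxy-bearing carbon, giving a racemic carbinol whose configuration, like the choice of carbonyl, is of no consequence because both possibilities collapse to the same quinone in step 12.

Step 12
Reactants: 20 macrocyclic 4-ethynyl-4-hydroxycyclobut-2-en-1-one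
Product: 23 marchantinquinone, via the enynyl ketene 21 (not isolated), via the phenoxyl/aryl diradical 22 (not isolated)
Conditions: toluene (0.005 M, degassed), 110 °C
Reagents that add atoms: none
Why: Heating should open the cyclobutenone by conrotatory 4π electrocyclic cleavage of the C(=O)–C(OH) bond to the conjugated ketene 21, the hydroxyl rotating outward (donor torquoselectivity) so that the ethynyl group ends up syn to the ketene. The ketene carbon then bonds to the terminal alkyne carbon, a six-ring closure of 6-endo type (Moore cyclisation) that gives the σ,π-diradical 22 (phenoxyl oxygen at C1, carbon radical at C5), and transfer of the hydroxyl hydrogen to the carbon radical delivers the quinone without any oxidant. The closest known reaction type is the Moore rearrangement of 4-alkynyl-4-hydroxycyclobutenones to 1,4-benzoquinones. No stereocentre is formed, and the racemic carbinol centre of 20 disappears. The step needs six-ring closure to win over the five-ring (5-exo) closure that leads to an alkylidenecyclopentenedione; the terminal alkyne, which carries no radical-stabilising substituent, secures this, and dilution suppresses capture of the ketene by the free phenol. The macrocycle spans only the two alkene carbons and holds the aryloxy and alkyl groups syn, which fixes the s-cis geometry that ring closure requires.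

**Compound list**

1 | 3,4-dihydroxybenzaldehyde | O=Cc1ccc(O)c(O)c1 | starting material
2 | 3-hydroxy-4-(methoxymethoxy)benzaldehyde | O=Cc1ccc(OCOC)c(O)c1 | intermediate
3 | 2-(4-bromophenyl)ethanol | OCCc1ccc(Br)cc1 | starting material
4 | 3-[4-(2-hydroxyethyl)phenoxy]-4-(methoxymethoxy)benzaldehyde | O=Cc1ccc(OCOC)c(Oc2ccc(CCO)cc2)c1 | intermediate
5 | 3-hydroxybenzyl alcohol | OCc1cccc(O)c1 | starting material
6 | (3-hydroxybenzyl)triphenylphosphonium bromide | [Br-].Oc1cccc(C[P+](c2ccccc2)(c2ccccc2)c2ccccc2)c1 | intermediate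
7 | potassium 3-[(triphenylphosphoranylidene)methyl]phenolate (ylide, not isolated) | [K+].[O-]c1cccc(C=P(c2ccccc2)(c2ccccc2)c2ccccc2)c1 | intermediate
8 | 3-{2-[3-[4-(2-hydroxyethyl)phenoxy]-4-(methoxymethoxy)phenyl]ethenyl}phenol (E/Z mixture, geometry not specified) | OCCc1ccc(cc1)Oc1cc(C=Cc2cccc(O)c2)ccc1OCOC | intermediate
9 | 3-{2-[3-[4-(2-hydroxyethyl)phenoxy]-4-(methoxymethoxy)phenyl]ethyl}phenol | OCCc1ccc(cc1)Oc1cc(CCc2cccc(O)c2)ccc1OCOC | intermediate
10 | 3-{2-[3-[4-(2-bromoethyl)phenoxy]-4-(methoxymethoxy)phenyl]ethyl}phenol | BrCCc1ccc(cc1)Oc1cc(CCc2cccc(O)c2)ccc1OCOC | intermediate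
11 | 2-[4-(2-bromoethyl)phenoxy]-1-(methoxymethoxy)-4-{2-[3-(methoxymethoxy)phenyl]ethyl}benzene | BrCCc1ccc(cc1)Oc1cc(CCc2cccc(OCOC)c2)ccc1OCOC | intermediate
12 | 3,4-diisopropoxycyclobut-3-ene-1,2-dione (diisopropyl squarate) | CC(C)OC1=C(OC(C)C)C(=O)C1=O | starting material
13 | Grignard reagent of 11 (not isolated) | Br[Mg]CCc1ccc(cc1)Oc1cc(CCc2cccc(OCOC)c2)ccc1OCOC | intermediate
14 | bromomagnesium alkoxide of the 4-hydroxy-2,3-diisopropoxy-4-(arylethyl)cyclobut-2-en-1-one adduct (not isolated) | CC(C)OC1=C(OC(C)C)C(O[Mg]Br)(CCc2ccc(cc2)Oc2cc(CCc3cccc(OCOC)c3)ccc2OCOC)C1=O | intermediate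
15 | O-trifluoroacetate of the 1,2-adduct (not isolated) | CC(C)OC1=C(OC(C)C)C(OC(=O)C(F)(F)F)(CCc2ccc(cc2)Oc2cc(CCc3cccc(OCOC)c3)ccc2OCOC)C1=O | intermediate
16 | 3-isopropoxy-4-[2-(4-{2-(methoxymethoxy)-5-[2-(3-(methoxymethoxy)phenyl)ethyl]phenoxy}phenyl)ethyl]cyclobut-3-ene-1,2-dione | CC(C)OC1=C(CCc2ccc(cc2)Oc2cc(CCc3cccc(OCOC)c3)ccc2OCOC)C(=O)C1=O | intermediate
17 | 3-hydroxy-4-[2-(4-{2-hydroxy-5-[2-(3-hydroxyphenyl)ethyl]phenoxy}phenyl)ethyl]cyclobut-3-ene-1,2-dione | OC1=C(CCc2ccc(cc2)Oc2cc(CCc3cccc(O)c3)ccc2O)C(=O)C1=O | intermediate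
18 | 3-chloro-4-[2-(4-{2-hydroxy-5-[2-(3-hydroxyphenyl)ethyl]phenoxy}phenyl)ethyl]cyclobut-3-ene-1,2-dione (not isolated) | ClC1=C(CCc2ccc(cc2)Oc2cc(CCc3cccc(O)c3)ccc2O)C(=O)C1=O | intermediate
19 | macrocyclic 3-aryloxy-4-alkylcyclobut-3-ene-1,2-dione (18-membered ring, ring-B phenol free) | O=C1C(=O)C2=C1CCc1ccc(cc1)Oc1cc(ccc1O)CCc1cccc(c1)O2 | intermediate
20 | macrocyclic 4-ethynyl-4-hydroxycyclobut-2-en-1-one (racemic, stereocentre not specified) | O=C1C(O)(C#C)C2=C1CCc1ccc(cc1)Oc1cc(ccc1O)CCc1cccc(c1)O2 | intermediate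
21 | macrocyclic enynyl ketene, ethynyl syn to the ketene (not isolated) | O=C=C1CCc2ccc(cc2)Oc2cc(ccc2O)CCc2cccc(c2)O/C1=C(\O)C#C | intermediate
22 | phenoxyl/aryl σ,π-diradical (not isolated) | [O]c1c[c]c(O)c2c1CCc1ccc(cc1)Oc1cc(ccc1O)CCc1cccc(c1)O2 | intermediate
23 | marchantinquinone | O=C1C=CC(=O)C2=C1CCc1ccc(cc1)Oc1cc(ccc1O)CCc1cccc(c1)O2 | target

**Summary**

Total step count: 12. Longest linear sequence: 11 steps (steps 1, 2 and 4–12; step 3 is a one-step side branch).

**Steps most likely to fail**

Step 10. What may go wrong: intermolecular acylation of either free phenol outruns the 18-membered ring closure, so that oligomers form instead of the macrocycle. The fallback differentiates the two phenols instead of relying on ring strain. It sets out from compound 1, which is benzylated at the 4-hydroxyl (BnBr, NaHCO3, NaI, DMF, 40 °C) to 4-(benzyloxy)-3-hydroxybenzaldehyde F1. Ullmann coupling with 3 as in step 2 should give 4-(benzyloxy)-3-[4-(2-hydroxyethyl)phenoxy]benzaldehyde F2, and Wittig reaction with ylide 7 the benzyloxy stilbene F3. Diimide reduction (TsNHNH2, NaOAc, DME/H2O, reflux), which spares the benzyl ether, should give the benzyloxy bibenzyl F4. Appel bromination gives the benzyloxy bromide F5, and MOM protection of the ring-C phenol gives the benzyloxy MOM bromide F6. Its Grignard reagent F7 adds to 12 to give the magnesium alkoxide F8, and TFAA converts this into the trifluoroacetate F9, which collapses on aqueous work-up to the benzyloxy isopropoxy dione F10. 6 M HCl/THF removes the isopropyl group and the single MOM group and should give the benzyloxy semisquaric acid F11, in which only the ring-C phenol is free. Oxalyl chloride gives the benzyloxy chloride F12, and high-dilution cyclisation as in step 10 gives the O-benzyl macrocyclic dione F13. Hydrogenolysis (H2, Pd/C, EtOAc, rt, short contact time) then gives compound 19, where the fallback comes back to the route.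

Step 12. What may go wrong: closure of the ketene onto the inner alkyne carbon (five-ring mode, leading to an alkylidenecyclopentenedione) or capture of the ketene by a phenol competes with six-ring closure. The fallback uses the alkenyl instead of the alkynyl ring expansion, followed by oxidation. It sets out from compound 19. Vinylmagnesium bromide (3 equiv, THF, −78 °C) should give the macrocyclic 4-hydroxy-4-vinylcyclobutenone F14. On heating in toluene (110 °C) this should undergo 4π ring opening, 6π electrocyclisation (which can only form a six-membered ring) and tautomerisation to the macrocyclic hydroquinone F15. Oxidation with Ag2O (Et2O, rt), which takes the hydroquinone but not the isolated phenol, comes back to the route at compound 23.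

Step 11. What may go wrong: the magnesium phenoxide formed by the first equivalent attacks the vinylogous aryl ester of a second molecule (aryloxide exchange with opening of the macrocycle) or precipitates, so that carbonyl addition stalls. The fallback carries a temporary silyl ether through the rearrangement. It sets out from compound 19. TBSOTf and 2,6-lutidine (CH2Cl2, −78 °C) should give the O-TBS macrocyclic dione F16. Ethynylmagnesium bromide (1.5 equiv, THF, −78 °C) then gives the O-TBS ethynyl carbinol F17, and thermolysis as in step 12 gives the O-TBS quinone F18. HF·pyridine (THF, 0 °C) removes the silyl group and comes back to the route at compound 23.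

**Further compounds**

F1 | step 10 | 4-(benzyloxy)-3-hydroxybenzaldehyde | O=Cc1ccc(OCc2ccccc2)c(O)c1
F2 | step 10 | 4-(benzyloxy)-3-[4-(2-hydroxyethyl)phenoxy]benzaldehyde | O=Cc1ccc(OCc2ccccc2)c(Oc2ccc(CCO)cc2)c1
F3 | step 10 | 3-{2-[4-(benzyloxy)-3-[4-(2-hydroxyethyl)phenoxy]phenyl]ethenyl}phenol (E/Z mixture) | OCCc1ccc(cc1)Oc1cc(C=Cc2cccc(O)c2)ccc1OCc1ccccc1
F4 | step 10 | 3-{2-[4-(benzyloxy)-3-[4-(2-hydroxyethyl)phenoxy]phenyl]ethyl}phenol | OCCc1ccc(cc1)Oc1cc(CCc2cccc(O)c2)ccc1OCc1ccccc1
F5 | step 10 | 3-{2-[4-(benzyloxy)-3-[4-(2-bromoethyl)phenoxy]phenyl]ethyl}phenol | BrCCc1ccc(cc1)Oc1cc(CCc2cccc(O)c2)ccc1OCc1ccccc1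
F6 | step 10 | 1-(benzyloxy)-2-[4-(2-bromoethyl)phenoxy]-4-{2-[3-(methoxymethoxy)phenyl]ethyl}benzene | BrCCc1ccc(cc1)Oc1cc(CCc2cccc(OCOC)c2)ccc1OCc1ccccc1
F7 | step 10 | Grignard reagent of F6 | Br[Mg]CCc1ccc(cc1)Oc1cc(CCc2cccc(OCOC)c2)ccc1OCc1ccccc1
F8 | step 10 | bromomagnesium alkoxide of the squarate 1,2-adduct (benzyl series) | CC(C)OC1=C(OC(C)C)C(O[Mg]Br)(CCc2ccc(cc2)Oc2cc(CCc3cccc(OCOC)c3)ccc2OCc2ccccc2)C1=O
F9 | step 10 | O-trifluoroacetate of the 1,2-adduct (benzyl series) | CC(C)OC1=C(OC(C)C)C(OC(=O)C(F)(F)F)(CCc2ccc(cc2)Oc2cc(CCc3cccc(OCOC)c3)ccc2OCc2ccccc2)C1=O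
F10 | step 10 | 3-isopropoxy-4-[2-(4-{2-(benzyloxy)-5-[2-(3-(methoxymethoxy)phenyl)ethyl]phenoxy}phenyl)ethyl]cyclobut-3-ene-1,2-dione | CC(C)OC1=C(CCc2ccc(cc2)Oc2cc(CCc3cccc(OCOC)c3)ccc2OCc2ccccc2)C(=O)C1=O
F11 | step 10 | 3-hydroxy-4-[2-(4-{2-(benzyloxy)-5-[2-(3-hydroxyphenyl)ethyl]phenoxy}phenyl)ethyl]cyclobut-3-ene-1,2-dione | OC1=C(CCc2ccc(cc2)Oc2cc(CCc3cccc(O)c3)ccc2OCc2ccccc2)C(=O)C1=O
F12 | step 10 | 3-chloro-4-[2-(4-{2-(benzyloxy)-5-[2-(3-hydroxyphenyl)ethyl]phenoxy}phenyl)ethyl]cyclobut-3-ene-1,2-dione | ClC1=C(CCc2ccc(cc2)Oc2cc(CCc3cccc(O)c3)ccc2OCc2ccccc2)C(=O)C1=O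
F13 | step 10 | O-benzyl macrocyclic cyclobutenedione | O=C1C(=O)C2=C1CCc1ccc(cc1)Oc1cc(ccc1OCc1ccccc1)CCc1cccc(c1)O2
F14 | step 12 | macrocyclic 4-hydroxy-4-vinylcyclobut-2-en-1-one (racemic) | O=C1C(O)(C=C)C2=C1CCc1ccc(cc1)Oc1cc(ccc1O)CCc1cccc(c1)O2
F15 | step 12 | macrocyclic hydroquinone (dihydromarchantinquinone) | Oc1ccc(O)c2c1CCc1ccc(cc1)Oc1cc(ccc1O)CCc1cccc(c1)O2
F16 | step 11 | O-TBS macrocyclic cyclobutenedione | O=C1C(=O)C2=C1CCc1ccc(cc1)Oc1cc(ccc1O[Si](C)(C)C(C)(C)C)CCc1cccc(c1)O2
F17 | step 11 | O-TBS macrocyclic 4-ethynyl-4-hydroxycyclobut-2-en-1-one (racemic) | O=C1C(O)(C#C)C2=C1CCc1ccc(cc1)Oc1cc(ccc1O[Si](C)(C)C(C)(C)C)CCc1cccc(c1)O2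
F18 | step 11 | O-TBS marchantinquinone | O=C1C=CC(=O)C2=C1CCc1ccc(cc1)Oc1cc(ccc1O[Si](C)(C)C(C)(C)C)CCc1cccc(c1)O2
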